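The route rests on opening the 14-membered carbocycle at C7/C8: the (E)-C7=C8(Me)–C9(OAc) 2-methylallylic ester is read as a C7≡C8 cycloalkyne with a propargylic C9 oxygen. Ring-closing alkyne metathesis of a methyl-capped diyne makes the C7≡C8 bond and the macrocycle in one operation, with no alkene geometry at stake. The freed C9 hydroxyl then steers an anti hydrostannation, and tin-to-methyl exchange writes in the E-trisubstituted alkene. The metathesis precursor is an open-chain diyne that already carries the trans-fused γ-lactone (C1, C2), the C3 and C11 E-alkenes and a C9 tert-butyldimethylsilyl ether.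

Key step: step 20

Atom numbers (cembrane): C1 lactone β-CH, C2 lactone O–CH, C15/C16/C17 lactone α-carbon, carbonyl and exo-methylene. For CIP reasons only, C2 is (R) in all compounds lacking C17 and (S) once the exo-methylene is present.

Assumption: hex-1-en-5-yne serves as the C11–C14/C1/C2 unit, its terminal alkene being the latent C2 carboxyl; in step 18 the alkenyl flank of ketone 31 is taken as the larger carbonyl substituent, as is usual for enones.

Design choice: C9 is carried as a tert-butyldimethylsilyl ether instead of a more labile trialkylsilyl ether, because it must outlast organolithium, oxidation, borane and base steps and still fall to fluoride after ring closure.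

**Fragment B: C3–C7 alkenyl iodide**

Step 1
Reactants: 1 pent-3-yn-1-ol
Product: 2 pent-3-yn-1-yl 4-methylbenzenesulfonate
Conditions: TsCl, Et3N, DMAP (cat.), CH2Cl2, 0 °C → rt
Reagents that add atoms: 4-methylbenzenesulfonyl chloride, Cc1ccc(cc1)S(=O)(=O)Cl
Why: Sulfonylation of an unhindered primary alcohol is routine and turns the hydroxyl into the SN2 leaving group; the internal alkyne does not interfere.

Step 2
Reactants: 2 pent-3-yn-1-yl 4-methylbenzenesulfonate
Product: 3 hepta-1,5-diyne
Conditions: LiC≡CH·H2NCH2CH2NH2, DMSO, 10 °C → rt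
Reagents that add atoms: lithium acetylide ethylenediamine complex, [Li+].[C-]#C.NCCN
Why: SN2 alkylation of lithium acetylide by a primary tosylate in DMSO is the standard terminal-alkyne synthesis, and a sulfonate (not a halide) is chosen to keep E2 loss to the conjugated enyne small.

Step 3
Reactants: 3 hepta-1,5-diyne
Product: 5 (1E)-1-iodo-2-methylhept-1-en-5-yne, via alkenyldimethylalane 4 (not isolated)
Conditions: Me3Al, Cp2ZrCl2 (cat.), CH2Cl2, 0 °C → rt; then I2, THF, −30 °C → 0 °C
Reagents that add atoms: trimethylaluminium, C[Al](C)C; iodine, II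
Why: Negishi zirconium-catalysed methylalumination adds methyl and aluminium syn across the terminal alkyne only (internal dialkyl alkynes react far more slowly), methyl to the inner carbon, and iodinolysis of the C–Al bond with retention gives the E iodide that becomes C3=C4.

**Fragment A: C8–C14, C1, C2, C15, C16**

Step 4
Reactants: 6 hex-1-en-5-yne; 7 (R)-benzyl glycidyl ether
Product: 10 (2R,4E)-1-(benzyloxy)-5-methylnona-4,8-dien-2-ol, via alkenyldimethylalane 8 (not isolated), via lithium alkenylalanate 9 (not isolated)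
Conditions: Me3Al, Cp2ZrCl2 (cat.), CH2Cl2, 0 °C → rt; excess Me3Al evaporated; n-BuLi, hexane/THF, −78 → 0 °C; then 7, THF, 0 °C → rt
Reagents that add atoms: trimethylaluminium, C[Al](C)C
Why: The same Negishi carboalumination (the alkyne reacts, the terminal alkene does not) gives the E alkenylalane, whose butyl ate complex opens the epoxide by SN2 attack at the unsubstituted carbon, so C11=C12 geometry comes from the syn addition and C9 is carried over unchanged from the glycidyl ether as (R).

Step 5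
Reactants: 10 (2R,4E)-1-(benzyloxy)-5-methylnona-4,8-dien-2-ol
Product: 11 {[(2R,4E)-1-(benzyloxy)-5-methylnona-4,8-dien-2-yl]oxy}(tert-butyl)dimethylsilane
Conditions: TBSCl, imidazole, DMF, rt
Reagents that add atoms: tert-butyldimethylsilyl chloride, CC(C)(C)[Si](C)(C)Cl
Why: Imidazole-promoted silylation of a secondary alcohol is standard and installs the one C9 protecting group that is kept until after ring closure.

Step 6
Reactants: 11 {[(2R,4E)-1-(benzyloxy)-5-methylnona-4,8-dien-2-yl]oxy}(tert-butyl)dimethylsilane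
Product: 12 (2R,4E)-2-[(tert-butyldimethylsilyl)oxy]-5-methylnona-4,8-dien-1-ol
Conditions: lithium 4,4'-di-tert-butylbiphenylide, THF, −78 °C; NH4Cl quench at −78 °C
Reagents that add atoms: none
Why: Reductive debenzylation by the arene radical anion cleaves only the benzylic C–O bond (isolated alkenes and the silyl ether are inert at −78 °C), and the cold quench keeps the silyl group from migrating to the new primary alkoxide.

Step 7
Reactants: 12 (2R,4E)-2-[(tert-butyldimethylsilyl)oxy]-5-methylnona-4,8-dien-1-ol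
Product: 13 (2R,4E)-2-[(tert-butyldimethylsilyl)oxy]-5-methylnona-4,8-dienal
Conditions: Dess–Martin periodinane, CH2Cl2, 0 °C → rt
Reagents that add atoms: none
Why: Dess–Martin oxidation of a primary alcohol under near-neutral conditions should give the α-silyloxy aldehyde without epimerising C9; it is used without storage.

Step 8
Reactants: 13 (2R,4E)-2-[(tert-butyldimethylsilyl)oxy]-5-methylnona-4,8-dienal
Product: 14 tert-butyl{[(3R,5E)-1,1-dibromo-6-methyldeca-1,5,9-trien-3-yl]oxy}dimethylsilane
Conditions: CBr4, PPh3, Et3N, CH2Cl2, 0 °C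
Reagents that add atoms: tetrabromomethane, BrC(Br)(Br)Br
Why: Corey–Fuchs (Ramirez) dibromo-olefination by the ylide formed from CBr4 and PPh3 is a Wittig reaction that leaves the α-stereocentre untouched, with Et3N buffering the silyl ether against HBr.

Step 9
Reactants: 14 tert-butyl{[(3R,5E)-1,1-dibromo-6-methyldeca-1,5,9-trien-3-yl]oxy}dimethylsilane
Product: 16 tert-butyldimethyl{[(4R,6E)-7-methylundeca-6,10-dien-2-yn-4-yl]oxy}silane, via lithium acetylide 15 (not isolated)
Conditions: n-BuLi (2.2 equiv), THF, −78 °C; then MeI, −78 °C → rt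
Reagents that add atoms: iodomethane, CI
Why: Second stage of the Corey–Fuchs sequence: bromine–lithium exchange, Fritsch–Buttenberg–Wiechell 1,2-shift and deprotonation give the lithium acetylide, which is C-methylated by MeI to install the methyl cap needed for alkyne metathesis.

Step 10
Reactants: 16 tert-butyldimethyl{[(4R,6E)-7-methylundeca-6,10-dien-2-yn-4-yl]oxy}silane
Product: 18 (5E,8R)-8-[(tert-butyldimethylsilyl)oxy]-5-methylundec-5-en-9-yn-1-ol, via B-alkyl-9-BBN 17 (not isolated)
Conditions: 9-BBN, THF, 0 °C → rt; then NaOH, H2O2, 0 °C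
Reagents that add atoms: hydrogen peroxide, OO
Why: 9-BBN hydroborates the monosubstituted alkene anti-Markovnikov far faster than the trisubstituted alkene or the internal alkyne, and alkaline peroxide oxidation of the C–B bond gives the primary alcohol at C2.

Step 11
Reactants: 18 (5E,8R)-8-[(tert-butyldimethylsilyl)oxy]-5-methylundec-5-en-9-yn-1-ol
Product: 20 (5E,8R)-8-[(tert-butyldimethylsilyl)oxy]-5-methylundec-5-en-9-ynoic acid, via aldehyde 19 (not isolated)
Conditions: TEMPO (cat.), PhI(OAc)2, MeCN/H2O, rt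
Reagents that add atoms: water, O
Why: Nitroxyl-catalysed oxidation with PhI(OAc)2 in aqueous acetonitrile takes a primary alcohol through the aldehyde hydrate to the acid and leaves the alkyne, the trisubstituted alkene and the silyl ether alone.

Step 12
Reactants: 20 (5E,8R)-8-[(tert-butyldimethylsilyl)oxy]-5-methylundec-5-en-9-ynoic acid; 21 (4S)-4-benzyl-1,3-oxazolidin-2-one
Product: 23 (4S)-4-benzyl-3-[(5E,8R)-8-[(tert-butyldimethylsilyl)oxy]-5-methylundec-5-en-9-ynoyl]-1,3-oxazolidin-2-one, via mixed pivalic anhydride 22 (not isolated)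
Conditions: PivCl, Et3N, THF, −20 °C; then 21, LiCl, −20 °C → rt
Reagents that add atoms: none
Why: Acylation of the oxazolidinone by the mixed pivalic anhydride under Et3N/LiCl activation is the standard way to attach the Evans auxiliary without strong base.

Step 13
Reactants: 23 (4S)-4-benzyl-3-[(5E,8R)-8-[(tert-butyldimethylsilyl)oxy]-5-methylundec-5-en-9-ynoyl]-1,3-oxazolidin-2-one; 24 tert-butyl bromoacetate
Product: 26 tert-butyl (3R,6E,9R)-3-{[(4S)-4-benzyl-2-oxo-1,3-oxazolidin-3-yl]carbonyl}-9-[(tert-butyldimethylsilyl)oxy]-6-methyldodec-6-en-10-ynoate, via sodium Z-enolate 25 (not isolated)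
Conditions: NaN(SiMe3)2, THF, −78 °C; then 24, −78 → −40 °C
Reagents that add atoms: none
Why: Evans asymmetric alkylation: the chelated sodium Z-enolate is attacked by the reactive α-bromo ester on the face opposite the benzyl group of the (S)-auxiliary, which sets C1 as (R) and brings in C15–C16.

Step 14
Reactants: 26 tert-butyl (3R,6E,9R)-3-{[(4S)-4-benzyl-2-oxo-1,3-oxazolidin-3-yl]carbonyl}-9-[(tert-butyldimethylsilyl)oxy]-6-methyldodec-6-en-10-ynoate
Product: 27 tert-butyl (3R,6E,9R)-9-[(tert-butyldimethylsilyl)oxy]-3-(hydroxymethyl)-6-methyldodec-6-en-10-ynoate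
Conditions: LiBH4, MeOH (1 equiv), THF, 0 °C
Reagents that add atoms: none
Why: LiBH4 reduces the activated exocyclic imide carbonyl to the primary alcohol and releases the auxiliary while the hindered tert-butyl ester survives; C1 is not epimerised under these non-enolising conditions.

Step 15
Reactants: 27 tert-butyl (3R,6E,9R)-9-[(tert-butyldimethylsilyl)oxy]-3-(hydroxymethyl)-6-methyldodec-6-en-10-ynoate
Product: 28 tert-butyl (3R,6E,9R)-9-[(tert-butyldimethylsilyl)oxy]-3-formyl-6-methyldodec-6-en-10-ynoate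
Conditions: Dess–Martin periodinane, CH2Cl2, 0 °C → rt
Reagents that add atoms: none
Why: Dess–Martin oxidation should give the α-branched aldehyde under conditions that do not enolise it; it is taken on at once.

**Fragment union and lactone**

Step 16
Reactants: 28 tert-butyl (3R,6E,9R)-9-[(tert-butyldimethylsilyl)oxy]-3-formyl-6-methyldodec-6-en-10-ynoate; 5 (1E)-1-iodo-2-methylhept-1-en-5-yne
Product: 30 tert-butyl (3R,6E,9R)-9-[(tert-butyldimethylsilyl)oxy]-3-[(2E)-1-hydroxy-3-methyloct-2-en-6-yn-1-yl]-6-methyldodec-6-en-10-ynoate as both carbinol epimers, via alkenylchromium dichloride 29 (not isolated)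
Conditions: CrCl2 (excess), NiCl2 (cat.), DMSO, rt
Reagents that add atoms: none
Why: Nozaki–Hiyama–Kishi coupling: NiCl2-catalysed formation of the alkenylchromium reagent with retention of the E geometry and its chemoselective addition to the aldehyde in the presence of the ester and both alkynes forms C2–C3; the weak 1,2-induction from C1 is expected to give both C2 epimers, which converge in step 17.

Step 17
Reactants: 30 allylic alcohols (both C2 epimers)
Product: 31 tert-butyl (3R,6E,9R)-9-[(tert-butyldimethylsilyl)oxy]-6-methyl-3-[(2E)-3-methyloct-2-en-6-ynoyl]dodec-6-en-10-ynoate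
Conditions: Dess–Martin periodinane, CH2Cl2, 0 °C → rt
Reagents that add atoms: none
Why: Dess–Martin oxidation of the allylic alcohols merges both C2 epimers into one E enone under neutral conditions that spare the adjacent C1 stereocentre.

Step 18
Reactants: 31 tert-butyl (3R,6E,9R)-9-[(tert-butyldimethylsilyl)oxy]-6-methyl-3-[(2E)-3-methyloct-2-en-6-ynoyl]dodec-6-en-10-ynoate
Product: 32 tert-butyl (3R,6E,9R)-9-[(tert-butyldimethylsilyl)oxy]-3-[(1R,2E)-1-hydroxy-3-methyloct-2-en-6-yn-1-yl]-6-methyldodec-6-en-10-ynoate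
Conditions: (S)-2-methyl-CBS-oxazaborolidine, catecholborane, toluene, −78 °C
Reagents that add atoms: none
Why: Corey–Bakshi–Shibata reduction: the (S)-oxazaborolidine binds the ketone with the alkenyl flank in the large-group position and delivers hydride from catecholborane to one face, so C2 should be set as (R) by the catalyst and not by the weak bias of C1; catecholborane at −78 °C does not hydroborate the alkenes or alkynes.

Step 19
Reactants: 32 tert-butyl (3R,6E,9R)-9-[(tert-butyldimethylsilyl)oxy]-3-[(1R,2E)-1-hydroxy-3-methyloct-2-en-6-yn-1-yl]-6-methyldodec-6-en-10-ynoate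
Product: 33 (4R,5R)-4-[(3E,6R)-6-[(tert-butyldimethylsilyl)oxy]-3-methylnon-3-en-7-yn-1-yl]-5-[(1E)-2-methylhept-1-en-5-yn-1-yl]oxolan-2-one (seco-diyne trans-lactone)
Conditions: KOC(CH3)3 (cat.), THF, 0 °C → rt
Reagents that add atoms: none
Why: Base-catalysed intramolecular transesterification (5-exo attack of the C2 alkoxide on the tert-butyl ester) closes the γ-lactone without breaking any bond at C1 or C2, so the anti hydroxy ester gives the trans lactone; base is preferred to acid because the allylic carbinol would ionise under acid.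

**Ring closure and endgame**

Step 20
Reactants: 33 seco-diyne trans-lactone with C9 tert-butyldimethylsilyl ether
Product: 34 14-membered C7≡C8 cycloalkyne trans-lactone with C9 tert-butyldimethylsilyl ether (1R,2R,9R; 3E,11E)
Conditions: Mo(≡CC6H4-4-OMe)(OSiPh3)3 (15 mol%), 5 Å molecular sieves, toluene (0.002 M), 60–80 °C
Reagents that add atoms: none
Why: The molybdenum alkylidyne adds to one methyl-capped alkyne of 33 in a [2+2] sense to give a metallacyclobutadiene, cycloreversion expels but-2-yne (trapped by the sieves) and leaves a substrate-bound alkylidyne, which closes the ring by the same cycloaddition–cycloreversion on the second alkyne. The closest known reaction type is ring-closing alkyne metathesis of methyl-capped diynes to unstrained macrocyclic alkynes with triarylsilanolate molybdenum alkylidynes. The 14-membered carbocycle closes by end-to-end union of C7 and C8 across the trans-fused γ-lactone, an unstrained macrocyclisation run at high dilution. No stereocentre is formed, C1, C2 and C9 are remote from the reacting carbons, and a cycloalkyne poses no E/Z question. The step needs alkyne-over-alkene chemoselectivity and ring closure over oligomerisation: the alkylidyne does not engage the trisubstituted alkenes, the lactone or the silyl ether, and dilution together with removal of but-2-yne should favour the cyclic product.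

Step 21
Reactants: 34 cycloalkyne trans-lactone C9 silyl ether
Product: 35 14-membered C7≡C8 cycloalkyne trans-lactone with free C9 hydroxyl (1R,2R,9R; 3E,11E)
Conditions: Bu4NF, AcOH, THF, 0 °C → rt
Reagents that add atoms: none
Why: Fluoride cleaves the propargylic silyl ether at silicon, and acetic acid buffering keeps the ammonium alkoxide from opening the lactone.

Step 22
Reactants: 35 cycloalkyne propargylic alcohol
Product: 36 (7Z)-8-(tributylstannyl) macrocyclic C9 allylic alcohol trans-lactone (1R,2R,9R; 3E,11E)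
Conditions: [Cp*RuCl]4 (cat.), Bu3SnH, CH2Cl2, rt
Reagents that add atoms: tributyltin hydride, CCCC[SnH](CCCC)CCCC
Why: Ruthenium-catalysed trans-hydrostannation: the free C9 hydroxyl hydrogen-bonds to the chloride ligand of the Cp*RuCl unit and steers tin to the proximal carbon C8 while hydrogen is delivered anti to C7, giving the Z alkenylstannane (tin cis to C6); the trisubstituted alkenes and the lactone are not touched.

Step 23
Reactants: 36 (7Z)-8-(tributylstannyl) macrocyclic allylic alcohol
Product: 38 (1R,2R,9R,3E,7E,11E)-9-hydroxycembra-3,7,11-trien-16,2-olide, via alkenylcopper 37 (not isolated)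
Conditions: MeI, Pd(PPh3)4 (cat.), copper thiophene-2-carboxylate Cu(O2CC4H3S), [Ph2PO2][NBu4], DMF, rt
Reagents that add atoms: iodomethane, CI
Why: Stille-type C-methylation under copper-assisted, fluoride-free conditions: tin-to-copper exchange (tin is sequestered as the phosphinate) and palladium-catalysed coupling with MeI replace tin by methyl with retention, which turns the Z stannane into the E C7=C8 alkene with C6 cis to the new methyl.

Step 24
Reactants: 38 (1R,2R,9R,3E,7E,11E)-9-hydroxycembra-3,7,11-trien-16,2-olide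
Product: 42 (1R,2S,9R,3E,7E,11E)-9-hydroxycembra-3,7,11,15(17)-tetraen-16,2-olide, via dilithium enolate alkoxide 39 (not isolated), via Mannich base 40 (not isolated), via trimethylammonium iodide 41 (not isolated)
Conditions: LiN(SiMe3)2 (2.5 equiv), THF, −78 °C; CH2=NMe2+ I−, −78 °C → rt; aq. NH4Cl; crude amine: MeI, CH2Cl2/MeOH, rt; then aq. NaHCO3, rt
Reagents that add atoms: N,N-dimethylmethyleneiminium iodide (Eschenmoser's salt), C=[N+](C)C.[I-]
Why: Lactone α-methylenation by the Mannich route: excess amide base forms the C9 alkoxide and the lactone enolate, the enolate is aminomethylated at C15 by the iminium salt (any O-aminomethyl aminal at C9 is hydrolysed on work-up), and N-methylation followed by mild-base elimination of trimethylamine gives the exocyclic C15=C17 alkene without touching C1, C2 or C9.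

Step 25
Reactants: 42 (1R,2S,9R,3E,7E,11E)-9-hydroxycembra-3,7,11,15(17)-tetraen-16,2-olide
Product: 43 (1R,2S,9R,3E,7E,11E)-9-acetoxycembra-3,7,11,15(17)-tetraen-16,2-olide (target)
Conditions: Ac2O, pyridine, DMAP (cat.), CH2Cl2, 0 °C → rt
Reagents that add atoms: acetic anhydride, CC(=O)OC(C)=O
Why: DMAP-catalysed acylation of the secondary allylic alcohol with acetic anhydride proceeds with retention at C9 and is mild enough for the α-methylene lactone.

**Compound list**

1 | pent-3-yn-1-ol | CC#CCCO | starting material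
2 | pent-3-yn-1-yl 4-methylbenzenesulfonate | CC#CCCOS(=O)(=O)c1ccc(C)cc1 | intermediate
3 | hepta-1,5-diyne | C#CCCC#CC | intermediate
4 | [(1E)-2-methylhept-1-en-5-yn-1-yl]dimethylalane | CC#CCC/C(C)=C/[Al](C)C | intermediate
5 | (1E)-1-iodo-2-methylhept-1-en-5-yne | CC#CCC/C(C)=C/I | intermediate
6 | hex-1-en-5-yne | C=CCCC#C | starting material
7 | (R)-benzyl glycidyl ether | C1O[C@H]1COCc1ccccc1 | starting material
8 | [(1E)-2-methylhexa-1,5-dien-1-yl]dimethylalane | C=CCC/C(C)=C/[Al](C)C | intermediate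
9 | lithium butyl[(1E)-2-methylhexa-1,5-dien-1-yl]dimethylaluminate | [Li+].C=CCC/C(C)=C/[Al-](C)(C)CCCC | intermediate
10 | (2R,4E)-1-(benzyloxy)-5-methylnona-4,8-dien-2-ol | C=CCC/C(C)=C/C[C@@H](O)COCc1ccccc1 | intermediate
11 | {[(2R,4E)-1-(benzyloxy)-5-methylnona-4,8-dien-2-yl]oxy}(tert-butyl)dimethylsilane | C=CCC/C(C)=C/C[C@@H](O[Si](C)(C)C(C)(C)C)COCc1ccccc1 | intermediate
12 | (2R,4E)-2-[(tert-butyldimethylsilyl)oxy]-5-methylnona-4,8-dien-1-ol | C=CCC/C(C)=C/C[C@@H](O[Si](C)(C)C(C)(C)C)CO | intermediate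
13 | (2R,4E)-2-[(tert-butyldimethylsilyl)oxy]-5-methylnona-4,8-dienal | C=CCC/C(C)=C/C[C@@H](O[Si](C)(C)C(C)(C)C)C=O | intermediate
14 | tert-butyl{[(3R,5E)-1,1-dibromo-6-methyldeca-1,5,9-trien-3-yl]oxy}dimethylsilane | C=CCC/C(C)=C/C[C@@H](O[Si](C)(C)C(C)(C)C)C=C(Br)Br | intermediate
15 | lithium acetylide of (3R,5E)-3-[(tert-butyldimethylsilyl)oxy]-6-methyldeca-5,9-dien-1-yne | C=CCC/C(C)=C/C[C@@H](O[Si](C)(C)C(C)(C)C)C#C[Li] | intermediate
16 | tert-butyldimethyl{[(4R,6E)-7-methylundeca-6,10-dien-2-yn-4-yl]oxy}silane | C=CCC/C(C)=C/C[C@@H](O[Si](C)(C)C(C)(C)C)C#CC | intermediate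
17 | 9-[(5E,8R)-8-[(tert-butyldimethylsilyl)oxy]-5-methylundec-5-en-9-yn-1-yl]-9-borabicyclo[3.3.1]nonane | B1(CCCC/C(C)=C/C[C@@H](O[Si](C)(C)C(C)(C)C)C#CC)C2CCCC1CCC2 | intermediate
18 | (5E,8R)-8-[(tert-butyldimethylsilyl)oxy]-5-methylundec-5-en-9-yn-1-ol | OCCCC/C(C)=C/C[C@@H](O[Si](C)(C)C(C)(C)C)C#CC | intermediate
19 | (5E,8R)-8-[(tert-butyldimethylsilyl)oxy]-5-methylundec-5-en-9-ynal | O=CCCC/C(C)=C/C[C@@H](O[Si](C)(C)C(C)(C)C)C#CC | intermediate
20 | (5E,8R)-8-[(tert-butyldimethylsilyl)oxy]-5-methylundec-5-en-9-ynoic acid | OC(=O)CCC/C(C)=C/C[C@@H](O[Si](C)(C)C(C)(C)C)C#CC | intermediate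
21 | (4S)-4-benzyl-1,3-oxazolidin-2-one | O=C1N[C@@H](Cc2ccccc2)CO1 | starting material
22 | mixed anhydride of acid 20 with pivalic acid | CC(C)(C)C(=O)OC(=O)CCC/C(C)=C/C[C@@H](O[Si](C)(C)C(C)(C)C)C#CC | intermediate
23 | (4S)-4-benzyl-3-[(5E,8R)-8-[(tert-butyldimethylsilyl)oxy]-5-methylundec-5-en-9-ynoyl]-1,3-oxazolidin-2-one | O=C(CCC/C(C)=C/C[C@@H](O[Si](C)(C)C(C)(C)C)C#CC)N1[C@@H](Cc2ccccc2)COC1=O | intermediate
24 | tert-butyl bromoacetate | CC(C)(C)OC(=O)CBr | starting material
25 | sodium (Z)-enolate of imide 23 | [Na+].[O-]/C(=C\CC/C(C)=C/C[C@@H](O[Si](C)(C)C(C)(C)C)C#CC)N1[C@@H](Cc2ccccc2)COC1=O | intermediate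
26 | tert-butyl (3R,6E,9R)-3-{[(4S)-4-benzyl-2-oxo-1,3-oxazolidin-3-yl]carbonyl}-9-[(tert-butyldimethylsilyl)oxy]-6-methyldodec-6-en-10-ynoate | O=C([C@@H](CC(=O)OC(C)(C)C)CC/C(C)=C/C[C@@H](O[Si](C)(C)C(C)(C)C)C#CC)N1[C@@H](Cc2ccccc2)COC1=O | intermediate
27 | tert-butyl (3R,6E,9R)-9-[(tert-butyldimethylsilyl)oxy]-3-(hydroxymethyl)-6-methyldodec-6-en-10-ynoate | OC[C@@H](CC(=O)OC(C)(C)C)CC/C(C)=C/C[C@@H](O[Si](C)(C)C(C)(C)C)C#CC | intermediate
28 | tert-butyl (3R,6E,9R)-9-[(tert-butyldimethylsilyl)oxy]-3-formyl-6-methyldodec-6-en-10-ynoate | O=C[C@@H](CC(=O)OC(C)(C)C)CC/C(C)=C/C[C@@H](O[Si](C)(C)C(C)(C)C)C#CC | intermediate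
29 | [(1E)-2-methylhept-1-en-5-yn-1-yl]chromium dichloride (trivalent chromium) | CC#CCC/C(C)=C/[Cr](Cl)Cl | intermediate
30 | tert-butyl (3R,6E,9R)-9-[(tert-butyldimethylsilyl)oxy]-3-[(2E)-1-hydroxy-3-methyloct-2-en-6-yn-1-yl]-6-methyldodec-6-en-10-ynoate, both carbinol (C2) epimers | CC#CCC/C(C)=C/C(O)[C@@H](CC(=O)OC(C)(C)C)CC/C(C)=C/C[C@@H](O[Si](C)(C)C(C)(C)C)C#CC | intermediate
31 | tert-butyl (3R,6E,9R)-9-[(tert-butyldimethylsilyl)oxy]-6-methyl-3-[(2E)-3-methyloct-2-en-6-ynoyl]dodec-6-en-10-ynoate | CC#CCC/C(C)=C/C(=O)[C@@H](CC(=O)OC(C)(C)C)CC/C(C)=C/C[C@@H](O[Si](C)(C)C(C)(C)C)C#CC | intermediate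
32 | tert-butyl (3R,6E,9R)-9-[(tert-butyldimethylsilyl)oxy]-3-[(1R,2E)-1-hydroxy-3-methyloct-2-en-6-yn-1-yl]-6-methyldodec-6-en-10-ynoate | CC#CCC/C(C)=C/[C@H](O)[C@@H](CC(=O)OC(C)(C)C)CC/C(C)=C/C[C@@H](O[Si](C)(C)C(C)(C)C)C#CC | intermediate
33 | seco-diyne trans-lactone, (4R,5R)-4-[(3E,6R)-6-[(tert-butyldimethylsilyl)oxy]-3-methylnon-3-en-7-yn-1-yl]-5-[(1E)-2-methylhept-1-en-5-yn-1-yl]oxolan-2-one | CC#CCC/C(C)=C/[C@@H]1OC(=O)C[C@H]1CC/C(C)=C/C[C@@H](O[Si](C)(C)C(C)(C)C)C#CC | intermediate
34 | 14-membered C7≡C8 cycloalkyne trans-lactone, C9 tert-butyldimethylsilyl ether (1R,2R,9R; 3E,11E) | O=C1C[C@H]2CC/C(C)=C/C[C@@H](O[Si](C)(C)C(C)(C)C)C#CCC/C(C)=C/[C@@H]2O1 | intermediate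
35 | 14-membered C7≡C8 cycloalkyne trans-lactone, free C9 hydroxyl (1R,2R,9R; 3E,11E) | O=C1C[C@H]2CC/C(C)=C/C[C@@H](O)C#CCC/C(C)=C/[C@@H]2O1 | intermediate
36 | (7Z)-8-(tributylstannyl) macrocyclic C9 alcohol trans-lactone (1R,2R,9R; 3E,11E) | O=C1C[C@H]2CC/C(C)=C/C[C@@H](O)/C([Sn](CCCC)(CCCC)CCCC)=C/CC/C(C)=C/[C@@H]2O1 | intermediate
37 | C8 alkenylcopper corresponding to 36 (monovalent copper) | O=C1C[C@H]2CC/C(C)=C/C[C@@H](O)/C([Cu])=C/CC/C(C)=C/[C@@H]2O1 | intermediate
38 | (1R,2R,9R,3E,7E,11E)-9-hydroxycembra-3,7,11-trien-16,2-olide | O=C1C[C@H]2CC/C(C)=C/C[C@@H](O)/C(C)=C/CC/C(C)=C/[C@@H]2O1 | intermediate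
39 | dilithium C15 enolate / C9 alkoxide of 38 | [Li+].[Li+].[O-]C1=C[C@H]2CC/C(C)=C/C[C@@H]([O-])/C(C)=C/CC/C(C)=C/[C@@H]2O1 | intermediate
40 | 15-[(dimethylamino)methyl] derivative of 38 (Mannich base, C15 configuration not defined) | O=C1C(CN(C)C)[C@H]2CC/C(C)=C/C[C@@H](O)/C(C)=C/CC/C(C)=C/[C@@H]2O1 | intermediate
41 | trimethylammonium iodide from 40 | O=C1C(C[N+](C)(C)C)[C@H]2CC/C(C)=C/C[C@@H](O)/C(C)=C/CC/C(C)=C/[C@@H]2O1.[I-] | intermediate
42 | (1R,2S,9R,3E,7E,11E)-9-hydroxycembra-3,7,11,15(17)-tetraen-16,2-olide | C=C1C(=O)O[C@H]2/C=C(\C)CC/C=C(\C)[C@H](O)C/C=C(\C)CC[C@H]12 | intermediate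
43 | CNP0129197.1, (1R,2S,9R,3E,7E,11E)-9-acetoxycembra-3,7,11,15(17)-tetraen-16,2-olide | C=C1C(=O)O[C@H]2/C=C(\C)CC/C=C(\C)[C@H](OC(C)=O)C/C=C(\C)CC[C@H]12 | target

**Step count and risk**

Total step count: 25. Longest linear sequence: 22 steps (steps 4–25, from hex-1-en-5-yne); steps 1–3 are the side branch to iodide 5.

Steps most likely to fail:

1. Step 20 (ring-closing alkyne metathesis). Intermolecular metathesis may outrun ring closure, so that oligomers grow instead of the 14-membered ring, because the trans-lactone holds the two alkyne arms apart. The fallback makes C7≡C8 between two molecules and closes the ring at C2–C3 instead. It sets out from imide 26 and iodide 5. Alkyne cross-metathesis of 26 with excess 5 under the same molybdenum alkylidyne should give the iodo-enyne imide F1. LiBH4 then removes the auxiliary to give the alcohol F2, and Dess–Martin oxidation gives the aldehyde F3. Intramolecular CrCl2/NiCl2 coupling at high dilution closes the carbocycle as the allylic alcohols F4. Oxidation to the macrocyclic enone F5, oxazaborolidine reduction to the (2R)-alcohol F6 and KOC(CH3)3-catalysed lactonisation come back to the route at cycloalkyne 34.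

2. Step 18 (oxazaborolidine reduction). Facial selectivity may be poor if the branched C1 flank competes with the alkenyl flank for the large-group role, or if catalyst and C1 are mismatched. The fallback drops the redox correction and sets out from the epimer mixture 30. KOC(CH3)3-catalysed lactonisation of 30 gives 33 together with its C2 epimer, the cis-lactone F7; the two diastereomeric γ-lactones are separated by chromatography, and the route is rejoined at 33.

3. Step 24 (α-methylenation with the C9 hydroxyl free). The C9 alkoxide may be aminomethylated irreversibly or may interfere with clean enolisation of the lactone. The fallback masks the hydroxyl and sets out from 38. Et3SiCl/imidazole gives the triethylsilyl ether F8. The same enolate Mannich reaction gives the amine F9, MeI gives the ammonium iodide F10, and NaHCO3 gives the α-methylene lactone silyl ether F11. HF·pyridine then removes the silyl group and returns to 42.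

Further compounds
F1 | step 20 | tert-butyl (3R,6E,9R,14E)-3-{[(4S)-4-benzyl-2-oxo-1,3-oxazolidin-3-yl]carbonyl}-9-[(tert-butyldimethylsilyl)oxy]-15-iodo-6,14-dimethylpentadeca-6,14-dien-10-ynoate | O=C([C@@H](CC(=O)OC(C)(C)C)CC/C(C)=C/C[C@@H](O[Si](C)(C)C(C)(C)C)C#CCC/C(C)=C/I)N1[C@@H](Cc2ccccc2)COC1=O
F2 | step 20 | tert-butyl (3R,6E,9R,14E)-9-[(tert-butyldimethylsilyl)oxy]-3-(hydroxymethyl)-15-iodo-6,14-dimethylpentadeca-6,14-dien-10-ynoate | OC[C@@H](CC(=O)OC(C)(C)C)CC/C(C)=C/C[C@@H](O[Si](C)(C)C(C)(C)C)C#CCC/C(C)=C/I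
F3 | step 20 | tert-butyl (3R,6E,9R,14E)-9-[(tert-butyldimethylsilyl)oxy]-3-formyl-15-iodo-6,14-dimethylpentadeca-6,14-dien-10-ynoate | O=C[C@@H](CC(=O)OC(C)(C)C)CC/C(C)=C/C[C@@H](O[Si](C)(C)C(C)(C)C)C#CCC/C(C)=C/I
F4 | step 20 | 14-membered C7≡C8 cycloalkyne with C2 hydroxyl (both epimers), C1 tert-butoxycarbonylmethyl and C9 silyl ether | CC(C)(C)OC(=O)C[C@H]1CC/C(C)=C/C[C@@H](O[Si](C)(C)C(C)(C)C)C#CCC/C(C)=C/C1O
F5 | step 20 | 14-membered C7≡C8 cycloalkyne C2 enone with C1 tert-butoxycarbonylmethyl and C9 silyl ether | CC(C)(C)OC(=O)C[C@H]1CC/C(C)=C/C[C@@H](O[Si](C)(C)C(C)(C)C)C#CCC/C(C)=C/C1=O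
F6 | step 20 | (2R)-alcohol from F5 | CC(C)(C)OC(=O)C[C@H]1CC/C(C)=C/C[C@@H](O[Si](C)(C)C(C)(C)C)C#CCC/C(C)=C/[C@@H]1O
F7 | step 18 | cis-lactone, the C2 epimer of 33 | CC#CCC/C(C)=C/[C@H]1OC(=O)C[C@H]1CC/C(C)=C/C[C@@H](O[Si](C)(C)C(C)(C)C)C#CC
F8 | step 24 | C9 triethylsilyl ether of 38 | O=C1C[C@H]2CC/C(C)=C/C[C@@H](O[Si](CC)(CC)CC)/C(C)=C/CC/C(C)=C/[C@@H]2O1
F9 | step 24 | 15-[(dimethylamino)methyl] derivative of F8 | O=C1C(CN(C)C)[C@H]2CC/C(C)=C/C[C@@H](O[Si](CC)(CC)CC)/C(C)=C/CC/C(C)=C/[C@@H]2O1
F10 | step 24 | trimethylammonium iodide from F9 | O=C1C(C[N+](C)(C)C)[C@H]2CC/C(C)=C/C[C@@H](O[Si](CC)(CC)CC)/C(C)=C/CC/C(C)=C/[C@@H]2O1.[I-]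
F11 | step 24 | C9 triethylsilyl ether of 42 | O=C1C(=C)[C@H]2CC/C(C)=C/C[C@@H](O[Si](CC)(CC)CC)/C(C)=C/CC/C(C)=C/[C@@H]2O1
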